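# Synthesis proposal for 9-acetylisoobtusol

## Structural features

The target is a chamigrane: two cyclohexane rings share the quaternary spiro carbon C6. Ring A (C6 to C11) carries an exocyclic methylene on C7, an acetoxy group on C9, a bromine on C10 and a gem-dimethyl group on C11. Ring B (C6, C1 to C5) carries a secondary chloride on C2 and a tertiary bromide with a methyl group on C3.

C6 is bonded to the fully substituted C11, so two quaternary carbons stand next to each other. C9 and C10 are adjacent stereocentres with oxygen and bromine cis, and C10 is neopentyl, which excludes SN2 chemistry there. C2 and C3 are adjacent with the halogens trans, and both relate to C6 only through the ring.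

Ring B prefers the chair with the sp2 carbon C7 axial and C11 equatorial. In the target this makes the C2 chlorine and the C3 bromine trans-diaxial, with chlorine syn-axial to C7.

Fragile groups are the tertiary bromide (ionisation, loss of HBr), the 1,1-disubstituted alkene (acid-induced migration into the ring), the acetate and, on the way, any α-bromo carbonyl compound.

The difficulty is threefold: the congested C6–C11 bond with absolute control at C6, the cis bromohydrin unit beside C11, and a bromochloride with bromine on the more substituted carbon, the opposite of what a simple BrCl addition gives.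

The key step uses the homoallylic alcohol pattern C7(=CH2)–C8H2–C9H(O) of ring A. It is the retron of an ene reaction between an aldehyde at C9 and an isopropenyl group on C6, so the C8–C9 bond, the methylene group and the C9 carbinol arise together.

## Logic of the disconnections

**C3–Br (25 to 23).** Anti addition of BrCl to the C2=C3 alkene of 21 would be shorter. It would pass through a bromonium ion that chloride opens at the methyl-bearing C3, which puts the halogens on the wrong carbons. If chlorine sits on C2 first and bromide arrives last at a C3 cation, the bridging atom is chlorine. Then the preference for the more substituted carbon and the trans-diaxial preference both send bromide to C3, anti to chlorine. So 25 is cut to the tertiary alcohol 23, through the ion pair 24. Gain: the most labile group is made last. Demand: ionisation of a tertiary C–O bond without free acid, and bromide capture faster than proton loss.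

**C2–Cl and the oxirane (23 to 22 to 21).** The C2–Cl bond is cut to the oxirane 22, and its two C–O bonds to the alkene 21. An oxirane on the face of ring B anti to the axial C7 can only open trans-diaxially at the secondary C2. One face selection, governed by C6, therefore fixes both C2 and C3. Demand: the peracid must choose the trisubstituted alkene over the C7 methylene and the face anti to C7, and chloride must attack by SN2.

**C3–CH3 (21 to 20 to 18).** The methyl bond is cut to the enol triflate 20, which goes back to the enone 18 by conjugate reduction and O-triflation. The saturated ketone is nearly symmetric, and only the enone fixes the alkene at C2=C3. Gain: ring B returns to the electron-poor enone that the key step needs as an inert spectator. Demand: 1,4-hydride delivery in the presence of an acetate and a bromide.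

**Acetate (18 to 17).** The acetate C–O bond is cut. The ester is the group of the target and protects the C9 hydroxyl through the enolate and organometallic steps, so no protecting group has to be removed.

**C8–C9, the key cut (17 to 16).** Ring A opens at C8–C9 to the aldehyde 16 with an isopropenyl group on C6. The cut removes a ring and a stereocentre and leaves a monocyclic enone. Demand: a chair transition state with axial oxygen and equatorial bromine, and a C10 configuration that survives until the ring closes.

**C10–Br (16 to 15).** The bromine is introduced last before ring closure because an α-bromo aldehyde is configurationally labile. Catalyst control is needed because C6 is too remote to direct C10.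

**C3 carbonyl and the acetal (15 to 14 to 13).** The ring B carbonyl is cut back to the allylic methylene of 13, and the aldehyde is masked as its dimethyl acetal. Oxidising after homologation, on the acetal, avoids taking an enone through hydride and ylide steps and avoids exposing a free aldehyde to peroxyl radicals. Demand: the oxidant must prefer the single ring methylene over the isopropenyl methyl.

**C9–C10 (13 to 11).** One carbon is removed by a retro-Wittig cut. Gain: 11 is a non-enolisable aldehyde whose carbonyl carbon is the former acyl carbon of the rearrangement. Demand: olefination of a hindered aldehyde.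

**C6–C11 (11 to 10 to 7).** The bond between the two quaternary carbons is cut by a retro [3,3] shift, after redox adjustment from aldehyde to alcohol to ester. An intramolecular, suprafacial shift is the safest way to join two fully substituted carbons and it moves the carbinol configuration of 7 to C6. Gain: the quaternary stereocentre is reduced to a secondary allylic alcohol. Demand: the ketene acetal must rearrange before the dienyl ester ionises.

**Ester, carbinol and isopropenyl (7 to 1, 2 and 6).** The ester C–O bond leads to 5 and 6. The carbinol C–H bond leads to the dienone 4 by enantioselective reduction. The ring–isopropenyl bond leads to 1 and 2. Demand: one reagent-controlled stereocentre, from which all others follow.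

## Other disconnections considered

**Alternative 1:** The cut removes the C6–C1 bond of ring B and the C2–Cl bond in one operation.

- Forward step: copper-catalysed atom-transfer radical cyclisation of A2, a ring A vinylogous ester with a tertiary chlorine on C6 and the chain C5–C4–C3(Me)(OSiEt3)–C2H=C1H2. CuCl with tris(2-pyridylmethyl)amine (monovalent copper) abstracts the C6 chlorine, the α-keto radical closes 6-endo on the vinyl terminus C1, and the C2 radical takes chlorine back from the divalent copper chloride to give A1.
- In favour: ring B, the spiro centre and the secondary chloride arise in one catalytic, redox-neutral step, and A2 is robust. The C3 oxygen is already trans to chlorine, so ring B then needs only a hydroxyl-to-bromide exchange. That is shorter than the six steps from 17 to 25 and is the better solution for ring B.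
- Against: C6 and C2 are set by substrate control from the single C3 stereocentre through a radical chair, and 5-exo closure on C2 is a possible leak. Ring A remains a vinylogous ester, so the C7 methylene, C9 carbinol and C10 bromide must all be added later, the last two relative to a remote C6.
- Comparison: structurally the chosen plan finishes ring A in its ring-forming event and leaves ring B for later; this alternative does the reverse. Mechanistically a planar radical gives less predictable facial control than the ordered chair of the ene reaction, but it avoids a configurationally labile α-bromo aldehyde, which is a point in its favour. In step count it should be shorter or at least equal, since its precursor derives from a dimedone enol ether in few steps.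

**Alternative 2:** The cut is the C6–C11 bond of ring A.

- Forward step: the bromochloride A4, a 2-chloro-4-alkylidenecyclohexanone whose side chain ends in C10HBr–C11Me2Cl, is dissolved in hexafluoroisopropanol. The tertiary chloride ionises with participation of the neighbouring bromine, the tetrasubstituted C6=C7 alkene attacks C11 through C6 anti to the bridging bromine, and the C7 cation loses a proton from its methyl group to give A3.
- In favour: the bond between the two fully substituted carbons, ring A, the C10 bromide and the exocyclic alkene form together. C10 comes from a configurationally stable bromochloride and not from an α-bromo aldehyde, which is better than the chosen plan. Ring B already holds the C2 chloride beside a ketone, so methyl addition and one substitution finish it, again shorter than the chosen plan.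
- Against: the geometry of the tetrasubstituted alkene (C8 cis to C5) becomes the configuration of C6 and must be pure. The α-chloro ketone can epimerise. The cation may end by loss of a ring proton or by solvent capture, and the C9 silyloxy group next to the bromonium ion slows ionisation.
- Comparison: both plans close ring A. The chosen plan forms the easy C8–C9 bond after the quaternary pair has been secured by a sigmatropic shift with reliable chirality transfer. The alternative puts the greatest risk and the greatest gain into one cationic step. In convergence and step economy the alternative is better; in predictability of each single step the chosen plan is.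

**Alternative 3:** The cuts are C6–C5 and C1=C2, the two bonds of a Robinson-type annulation of ring B.

- Forward step: the formyl vinylogous ester A6 adds through C6 to methyl vinyl ketone A7 under a chiral bifunctional amine base. Amine-mediated aldol condensation of the methyl ketone with the formyl carbon closes ring B in the same pot to the spiro enone A5.
- In favour: the spiro core is reached in very few steps, clearly better than the ten steps to 17. The quaternary centre is set by a catalyst. Ring B of A5 is the same enone as in 17, so the ring B endgame would be identical (equal).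
- Against: the nucleophilic carbon lies next to the gem-dimethyl group, so the Michael addition builds the two adjacent quaternary carbons intermolecularly; this is slow and leaves the enantioselectivity uncertain. Ring A then still needs methylenation at C7, reduction at C9 and bromination at C10. The C10 configuration would depend on the small difference between the two arms of ring B at C6, whereas the chosen plan sets it by a catalyst. Two carbonyl systems must also be told apart.
- Comparison: structurally the alternative builds ring B on ring A, the chosen plan the opposite. Mechanistically it uses robust polar chemistry without a labile aldehyde, which is equal or better. In step economy it is better up to the spirocycle but returns part of that gain in the substrate-controlled functionalisation of ring A.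

Key step: step 10

Remark 1: locants C1 to C11 follow the ring A/ring B numbering with the spiro atom as C6, also where a systematic name would number differently.

Remark 2: the enantiomer of the oxazaborolidine in step 2 and of the pyrrolidine in step 9 is assigned from the usual transition-state models (enone alkene as the large group; bromine delivered anti to the shielding phenyl group); if either sense proves opposite, the mirror-image catalyst is used.

Remark 3: the configurations of 16 (2R, ring carbon R) and 17 (6R,9S,10R) map atom by atom onto those of 25, so no structure needed correction.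

## Route

Step 1
Reactants: 1 3-ethoxycyclohex-2-en-1-one; 2 isopropenylmagnesium bromide
Product: 4 3-(prop-1-en-2-yl)cyclohex-2-en-1-one, via tertiary carbinol adduct 3 (not isolated)
Conditions: THF, 0 °C → rt; then 1 M HCl, rt
Reagents that add atoms: water, O
Why: Stork–Danheiser transposition: the Grignard reagent adds 1,2 to the vinylogous ester, and aqueous acid ionises the tertiary allylic alcohol and hydrolyses the enol ether to the transposed dienone; no stereocentre is formed.

Step 2
Reactants: 4 3-(prop-1-en-2-yl)cyclohex-2-en-1-one
Product: 5 (1S)-3-(prop-1-en-2-yl)cyclohex-2-en-1-ol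
Conditions: (R)-2-methyl-CBS-oxazaborolidine (10 mol %), catecholborane, toluene, −78 °C; then MeOH, aq. NaOH
Reagents that add atoms: none
Why: Corey–Bakshi–Shibata reduction: the enone alkene acts as the large group, so the (R)-oxazaborolidine should deliver hydride to the face that gives the (S)-allylic alcohol; catecholborane at low temperature leaves the diene unhydroborated.

Step 3
Reactants: 5 (1S)-3-(prop-1-en-2-yl)cyclohex-2-en-1-ol; 6 isobutyryl chloride
Product: 7 (1S)-3-(prop-1-en-2-yl)cyclohex-2-en-1-yl 2-methylpropanoate
Conditions: pyridine, DMAP (cat.), CH2Cl2, 0 °C → rt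
Reagents that add atoms: none
Why: DMAP-catalysed acylation of a secondary allylic alcohol by an acid chloride; the carbinol stereocentre is not touched.

Step 4
Reactants: 7 (1S)-3-(prop-1-en-2-yl)cyclohex-2-en-1-yl 2-methylpropanoate
Product: 10 2-methyl-2-[(1R)-1-(prop-1-en-2-yl)cyclohex-2-en-1-yl]propan-1-ol, via silyl ketene acetal 8 (not isolated), via trimethylsilyl ester 9 (not isolated)
Conditions: LiN(i-Pr)2, Me3SiCl, THF, −78 °C → 65 °C; then LiAlH4, 0 °C → rt
Reagents that add atoms: none
Why: Ireland–Claisen rearrangement: the O-silyl ketene acetal of the isobutyrate (no E/Z issue) shifts suprafacially across the ring alkene, so the C6–C11 bond forms on the face that held the C–O bond and the carbinol configuration becomes that of the quaternary C6. The intramolecular [3,3] shift is the standard way to join two fully substituted carbons, and the crude silyl ester is reduced in the same flask by hydride to the neopentyl alcohol.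

Step 5
Reactants: 10 2-methyl-2-[(1R)-1-(prop-1-en-2-yl)cyclohex-2-en-1-yl]propan-1-ol
Product: 11 2-methyl-2-[(1R)-1-(prop-1-en-2-yl)cyclohex-2-en-1-yl]propanal
Conditions: Dess–Martin periodinane, CH2Cl2, rt
Reagents that add atoms: none
Why: Dess–Martin oxidation of a primary neopentyl alcohol; the aldehyde has no α-hydrogen and can neither enolise nor epimerise.

Step 6
Reactants: 11 2-methyl-2-[(1R)-1-(prop-1-en-2-yl)cyclohex-2-en-1-yl]propanal
Product: 13 (1R)-1-(4,4-dimethoxy-2-methylbutan-2-yl)-1-(prop-1-en-2-yl)cyclohex-2-ene, via methyl enol ether 12 (not isolated)
Conditions: Ph3P(CH2OMe)Cl, KN(SiMe3)2, THF, 0 °C → rt; then MeOH, pyridinium p-toluenesulfonate (cat.), rt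
Reagents that add atoms: (methoxymethyl)triphenylphosphonium chloride, COC[P+](c1ccccc1)(c1ccccc1)c1ccccc1.[Cl-]; methanol, CO
Why: Wittig methoxymethylenation adds C9 to the hindered but non-enolisable aldehyde, and acid-catalysed addition of methanol to the enol ether gives the dimethyl acetal in the same flask. The acetal masks the aldehyde against the radical oxidation of the next step; methanol as solvent traps the oxocarbenium ion far faster than the isopropenyl group can.

Step 7
Reactants: 13 (1R)-1-(4,4-dimethoxy-2-methylbutan-2-yl)-1-(prop-1-en-2-yl)cyclohex-2-ene
Product: 14 (4R)-4-(4,4-dimethoxy-2-methylbutan-2-yl)-4-(prop-1-en-2-yl)cyclohex-2-en-1-one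
Conditions: Rh2(cap)4 (cap = caprolactamate, 1 mol %), t-BuOOH, K2CO3 (cat.), CH2Cl2, rt
Reagents that add atoms: tert-butyl hydroperoxide, CC(C)(C)OO
Why: Allylic C–H oxidation by tert-butylperoxyl radicals: the ring alkene has a single allylic methylene (C3), secondary and unhindered, whereas the isopropenyl group offers only a primary methyl. This is the selectivity known from the oxidation of valencene-type hydrocarbons to nootkatone-type enones.

Step 8
Reactants: 14 (4R)-4-(4,4-dimethoxy-2-methylbutan-2-yl)-4-(prop-1-en-2-yl)cyclohex-2-en-1-one
Product: 15 3-methyl-3-[(1R)-4-oxo-1-(prop-1-en-2-yl)cyclohex-2-en-1-yl]butanal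
Conditions: 1 M HCl, THF, 0 °C → rt
Reagents that add atoms: water, O
Why: Acid hydrolysis of a dimethyl acetal; dilute aqueous acid at low temperature leaves the enone and the isopropenyl group alone and does not activate the aldehyde enough for ring closure.

Step 9
Reactants: 15 3-methyl-3-[(1R)-4-oxo-1-(prop-1-en-2-yl)cyclohex-2-en-1-yl]butanal
Product: 16 (2R)-2-bromo-3-methyl-3-[(1R)-4-oxo-1-(prop-1-en-2-yl)cyclohex-2-en-1-yl]butanal
Conditions: (2S,5S)-2,5-diphenylpyrrolidine (20 mol %), 4,4-dibromo-2,6-di-tert-butylcyclohexa-2,5-dien-1-one, PhCO2H (20 mol %), H2O (2 equiv), CH2Cl2/pentane, −40 °C; cold filtration through silica, used at once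
Reagents that add atoms: 4,4-dibromo-2,6-di-tert-butylcyclohexa-2,5-dien-1-one, CC(C)(C)C1=CC(Br)(Br)C=C(C(C)(C)C)C1=O
Why: Enamine-catalysed asymmetric α-bromination: the (E)-enamine formed with the C2-symmetric pyrrolidine is shielded on one face by a phenyl group and takes bromine from the mild dienone donor on the other, which should set (R)-C10 under catalyst control, independent of the remote C6. Aldehydes with a quaternary β-carbon belong to the known substrate class, the dienone does not attack the alkenes, and the labile product is carried on without storage.

Step 10
Reactants: 16 (2R)-2-bromo-3-methyl-3-[(1R)-4-oxo-1-(prop-1-en-2-yl)cyclohex-2-en-1-yl]butanal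
Product: 17 (6R,9S,10R)-10-bromo-9-hydroxy-11,11-dimethyl-7-methylidenespiro[5.5]undec-1-en-3-one
Conditions: Me2AlCl (3 equiv), CH2Cl2, −78 → −30 °C; then aq. NaHCO3
Reagents that add atoms: none
Why: Me2AlCl binds the aldehyde oxygen (a further equivalent is held by the enone), and the CH2 terminus of the isopropenyl group (C8) attacks C9 while a hydrogen of the allylic methyl passes to oxygen, in a concerted or tightly ion-paired ene process. The closest known reaction type is the Lewis acid promoted type 2 intramolecular carbonyl-ene cyclisation of 6-methylhept-6-enals to 3-methylenecyclohexanols. Ring A closes as a six-membered ring by attack on the carbonyl carbon with the C=O bond outside the new ring (6-exo), the tether being on the central carbon of the ene unit. The only new stereocentre, C9, is set by the chair transition state: the aluminium-bound oxygen must be axial to reach the methyl hydrogen and the C10 bromine prefers the equatorial site beside C11, which places oxygen and bromine cis. With (R)-C10 and (R)-C6 this chair has C5 axial and C1 equatorial and gives (9S), whereas the chair with axial bromine would suffer a 1,3-diaxial contact between bromine and C1. Chemoselectivity requires the 1,1-disubstituted alkene to be the only π-nucleophile, and the ring B alkene is part of an electron-poor enone and stays inert. A methylaluminium chloride is chosen because its methyl groups consume any proton set free, so that neither the α-bromo aldehyde nor the new exocyclic alkene meets acid, and the excess suppresses methyl transfer to the aldehyde.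

Step 11
Reactants: 17 (6R,9S,10R)-10-bromo-9-hydroxy-11,11-dimethyl-7-methylidenespiro[5.5]undec-1-en-3-one
Product: 18 (6R,9S,10R)-10-bromo-11,11-dimethyl-7-methylidene-3-oxospiro[5.5]undec-1-en-9-yl acetate
Conditions: Ac2O, pyridine, DMAP (cat.), CH2Cl2, 0 °C → rt
Reagents that add atoms: acetic anhydride, CC(=O)OC(C)=O
Why: DMAP-catalysed acetylation of the axial secondary alcohol; a cis bromohydrin cannot close to an epoxide, so the mild base is safe, and the ester is the group of the target.

Step 12
Reactants: 18 (6R,9S,10R)-10-bromo-11,11-dimethyl-7-methylidene-3-oxospiro[5.5]undec-1-en-9-yl acetate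
Product: 20 (6R,9S,10R)-10-bromo-11,11-dimethyl-7-methylidene-3-(trifluoromethylsulfonyloxy)spiro[5.5]undec-2-en-9-yl acetate, via lithium enolate 19 (not isolated)
Conditions: LiBH(s-Bu)3 (1.05 equiv), THF, −78 °C; then PhNTf2, −78 → 0 °C
Reagents that add atoms: N-phenylbis(trifluoromethanesulfonimide), O=S(=O)(N(c1ccccc1)S(=O)(=O)C(F)(F)F)C(F)(F)F
Why: Conjugate reduction with enolate trapping: the hindered borohydride adds hydride to C1 of the β-unsubstituted enone, and the regiodefined C2=C3 enolate is triflated on oxygen. One equivalent of hydride at −78 °C should leave the acetate and the neopentyl bromide untouched.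

Step 13
Reactants: 20 (6R,9S,10R)-10-bromo-11,11-dimethyl-7-methylidene-3-(trifluoromethylsulfonyloxy)spiro[5.5]undec-2-en-9-yl acetate
Product: 21 (6R,9S,10R)-10-bromo-3,11,11-trimethyl-7-methylidenespiro[5.5]undec-2-en-9-yl acetate
Conditions: Me2Zn, Pd(PPh3)4 (5 mol %), THF, 0 °C → rt
Reagents that add atoms: dimethylzinc, C[Zn]C
Why: Negishi cross-coupling: zerovalent palladium inserts into the enol triflate C–O bond, methyl passes from zinc to palladium, and reductive elimination forms the C3–CH3 bond. The organozinc tolerates the acetate, and the unactivated secondary bromide does not add to this catalyst.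

Step 14
Reactants: 21 (6R,9S,10R)-10-bromo-3,11,11-trimethyl-7-methylidenespiro[5.5]undec-2-en-9-yl acetate
Product: 22 (2R,3S,6R,9S,10R)-10-bromo-2,3-epoxy-3,11,11-trimethyl-7-methylidenespiro[5.5]undecan-9-yl acetate
Conditions: mCPBA (1.05 equiv), CH2Cl2, −20 → 0 °C
Reagents that add atoms: 3-chloroperoxybenzoic acid, O=C(OO)c1cccc(Cl)c1
Why: Prilezhaev epoxidation: the trisubstituted C2=C3 alkene is far more nucleophilic than the hindered 1,1-disubstituted C7 methylene. Ring B holds C7 axial, with its methylene carbon over C1, so the peracid should approach anti to C7, as in the epoxidation of steroid 2-enes anti to the angular methyl group.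

Step 15
Reactants: 22 (2R,3S,6R,9S,10R)-10-bromo-2,3-epoxy-3,11,11-trimethyl-7-methylidenespiro[5.5]undecan-9-yl acetate
Product: 23 (2S,3S,6R,9S,10R)-10-bromo-2-chloro-3-hydroxy-3,11,11-trimethyl-7-methylidenespiro[5.5]undecan-9-yl acetate
Conditions: LiCl, AcOH, THF, rt
Reagents that add atoms: lithium chloride, [Li+].[Cl-]
Why: Trans-diaxial SN2 opening of an epoxide: chloride, assisted by acetic acid, attacks the secondary C2 with inversion along the axial line of a chair-like transition state. C2 is both the less substituted carbon and the one required stereoelectronically, so (2S) is set and the tertiary C3 hydroxyl is left axial and anti to chlorine.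

Step 16
Reactants: 23 (2S,3S,6R,9S,10R)-10-bromo-2-chloro-3-hydroxy-3,11,11-trimethyl-7-methylidenespiro[5.5]undecan-9-yl acetate
Product: 25 9-acetylisoobtusol [(2S,3S,6R,9S,10R)-3,10-dibromo-2-chloro-3,11,11-trimethyl-7-methylidenespiro[5.5]undecan-9-yl acetate], via alkoxyiminium bromide 24 (not isolated)
Conditions: Me2C=C(Br)NMe2 (freshly prepared, 1.5 equiv), CH2Cl2, 0 °C → rt
Reagents that add atoms: 1-bromo-N,N,2-trimethylprop-1-en-1-amine, CC(C)=C(Br)N(C)C
Why: Dehydroxybromination of a tertiary alcohol under neutral conditions with an α-bromoenamine: the alkoxyiminium bromide ionises at C3 with loss of a neutral amide, assisted by the anti-periplanar C2 chlorine, and bromide returns to the tertiary carbon of the chlorine-bridged cation on the axial line anti to chlorine. This is net retention and gives the trans-diaxial (2S,3S) bromochloride. The preference for the more substituted carbon and the trans-diaxial preference both direct bromide to C3, and no free acid is present that could move the C7 methylene into the ring.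

## Compound list

1 | 3-ethoxycyclohex-2-en-1-one | CCOC1=CC(=O)CCC1 | starting material
2 | isopropenylmagnesium bromide | C=C(C)[Mg]Br | starting material
3 | 3-ethoxy-1-(prop-1-en-2-yl)cyclohex-2-en-1-ol (racemic, not isolated) | CCOC1=CC(O)(C(C)=C)CCC1 | intermediate
4 | 3-(prop-1-en-2-yl)cyclohex-2-en-1-one | C=C(C)C1=CC(=O)CCC1 | intermediate
5 | (1S)-3-(prop-1-en-2-yl)cyclohex-2-en-1-ol | C=C(C)C1=C[C@@H](O)CCC1 | intermediate
6 | isobutyryl chloride | CC(C)C(Cl)=O | starting material
7 | (1S)-3-(prop-1-en-2-yl)cyclohex-2-en-1-yl 2-methylpropanoate | C=C(C)C1=C[C@@H](OC(=O)C(C)C)CCC1 | intermediate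
8 | trimethyl({2-methyl-1-[(1S)-3-(prop-1-en-2-yl)cyclohex-2-en-1-yl]oxyprop-1-en-1-yl}oxy)silane (not isolated) | C=C(C)C1=C[C@@H](OC(O[Si](C)(C)C)=C(C)C)CCC1 | intermediate
9 | trimethylsilyl 2-methyl-2-[(1R)-1-(prop-1-en-2-yl)cyclohex-2-en-1-yl]propanoate (not isolated) | C[Si](C)(C)OC(=O)C(C)(C)[C@]1(C(C)=C)CCCC=C1 | intermediate
10 | 2-methyl-2-[(1R)-1-(prop-1-en-2-yl)cyclohex-2-en-1-yl]propan-1-ol | OCC(C)(C)[C@]1(C(C)=C)CCCC=C1 | intermediate
11 | 2-methyl-2-[(1R)-1-(prop-1-en-2-yl)cyclohex-2-en-1-yl]propanal | O=CC(C)(C)[C@]1(C(C)=C)CCCC=C1 | intermediate
12 | (1R)-1-[(3E/Z)-4-methoxy-2-methylbut-3-en-2-yl]-1-(prop-1-en-2-yl)cyclohex-2-ene (not isolated) | COC=CC(C)(C)[C@]1(C(C)=C)CCCC=C1 | intermediate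
13 | (1R)-1-(4,4-dimethoxy-2-methylbutan-2-yl)-1-(prop-1-en-2-yl)cyclohex-2-ene | COC(OC)CC(C)(C)[C@]1(C(C)=C)CCCC=C1 | intermediate
14 | (4R)-4-(4,4-dimethoxy-2-methylbutan-2-yl)-4-(prop-1-en-2-yl)cyclohex-2-en-1-one | COC(OC)CC(C)(C)[C@]1(C(C)=C)CCC(=O)C=C1 | intermediate
15 | 3-methyl-3-[(1R)-4-oxo-1-(prop-1-en-2-yl)cyclohex-2-en-1-yl]butanal | O=CCC(C)(C)[C@]1(C(C)=C)CCC(=O)C=C1 | intermediate
16 | (2R)-2-bromo-3-methyl-3-[(1R)-4-oxo-1-(prop-1-en-2-yl)cyclohex-2-en-1-yl]butanal | O=C[C@H](Br)C(C)(C)[C@]1(C(C)=C)CCC(=O)C=C1 | intermediate
17 | (6R,9S,10R)-10-bromo-9-hydroxy-11,11-dimethyl-7-methylidenespiro[5.5]undec-1-en-3-one | C=C1C[C@H](O)[C@H](Br)C(C)(C)[C@@]12CCC(=O)C=C2 | intermediate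
18 | (6R,9S,10R)-10-bromo-11,11-dimethyl-7-methylidene-3-oxospiro[5.5]undec-1-en-9-yl acetate | C=C1C[C@H](OC(C)=O)[C@H](Br)C(C)(C)[C@@]12CCC(=O)C=C2 | intermediate
19 | lithium (6R,9S,10R)-9-acetoxy-10-bromo-11,11-dimethyl-7-methylidenespiro[5.5]undec-2-en-3-olate (not isolated) | C=C1C[C@H](OC(C)=O)[C@H](Br)C(C)(C)[C@@]12CCC(O[Li])=CC2 | intermediate
20 | (6R,9S,10R)-10-bromo-11,11-dimethyl-7-methylidene-3-(trifluoromethylsulfonyloxy)spiro[5.5]undec-2-en-9-yl acetate | C=C1C[C@H](OC(C)=O)[C@H](Br)C(C)(C)[C@@]12CCC(OS(=O)(=O)C(F)(F)F)=CC2 | intermediate
21 | (6R,9S,10R)-10-bromo-3,11,11-trimethyl-7-methylidenespiro[5.5]undec-2-en-9-yl acetate | C=C1C[C@H](OC(C)=O)[C@H](Br)C(C)(C)[C@@]12CCC(C)=CC2 | intermediate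
22 | (2R,3S,6R,9S,10R)-10-bromo-2,3-epoxy-3,11,11-trimethyl-7-methylidenespiro[5.5]undecan-9-yl acetate (oxirane oxygen anti to C7) | C=C1C[C@H](OC(C)=O)[C@H](Br)C(C)(C)[C@@]12CC[C@]3(C)O[C@@H]3C2 | intermediate
23 | (2S,3S,6R,9S,10R)-10-bromo-2-chloro-3-hydroxy-3,11,11-trimethyl-7-methylidenespiro[5.5]undecan-9-yl acetate | C=C1C[C@H](OC(C)=O)[C@H](Br)C(C)(C)[C@@]12CC[C@](C)(O)[C@@H](Cl)C2 | intermediate
24 | N-[1-{[(2S,3S,6R,9S,10R)-9-acetoxy-10-bromo-2-chloro-3,11,11-trimethyl-7-methylidenespiro[5.5]undecan-3-yl]oxy}-2-methylpropylidene]-N-methylmethanaminium bromide (not isolated) | C=C1C[C@H](OC(C)=O)[C@H](Br)C(C)(C)[C@@]12CC[C@](C)(OC(C(C)C)=[N+](C)C)[C@@H](Cl)C2.[Br-] | intermediate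
25 | 9-acetylisoobtusol, (2S,3S,6R,9S,10R)-3,10-dibromo-2-chloro-3,11,11-trimethyl-7-methylidenespiro[5.5]undecan-9-yl acetate | C=C1C[C@H](OC(C)=O)[C@H](Br)C(C)(C)[C@@]12CC[C@](C)(Br)[C@@H](Cl)C2 | target

## Step count and least certain steps

Total step count: 16. Longest linear sequence: 16 steps (fully linear from 1; 2 and 6 enter as partners in steps 1 and 3).

**Step 10 (key step).** The aluminium-bound axial oxygen has a 1,3-diaxial contact with one methyl group of C11. This may divert part of the closure through the chair with equatorial oxygen, giving loss of the cis relation at C9/C10. Methyl transfer from aluminium to the very electrophilic aldehyde is a second leak. Fallback, setting out from 16: the closure is run as before and the trans bromohydrin F1 (alone or mixed with 17) is oxidised with Dess–Martin periodinane to the α-bromo ketone F2. Reduction with NaBH4 in MeOH/CH2Cl2 at −78 °C should take the saturated, halogen-activated ketone before the ring B enone. Hydride should enter from the equatorial side, because the axial approach is blocked by the axial methyl of C11, giving the axial alcohol cis to bromine. The route is rejoined at 17.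

**Step 16.** Proton loss from the C3 cation (from C4 or from the methyl group) may compete with bromide capture, and the β-chlorine slows ionisation. Fallback, setting out from 23: the alcohol is converted with trifluoroacetic anhydride and pyridine into the tertiary trifluoroacetate F3. This ester is solvolysed in hexafluoroisopropanol containing n-Bu4NBr and 2,6-lutidine. The strongly ionising, weakly nucleophilic and weakly basic medium favours the chlorine-bridged cation and its capture by bromide over elimination. The route is rejoined at 25.

**Step 9.** Enamine formation at the neopentyl-type aldehyde may be slow, and the product may epimerise at C10 through enamine or enol before ring closure, lowering stereocontrol at C10. Fallback, setting out from 15: bromination without stereocontrol (pyrrolidine cat., N-bromosuccinimide, CH2Cl2, −20 °C) gives 16 together with its C10 epimer F4. The mixture is cyclised as in step 10. Each epimer should close through its own chair with equatorial bromine, giving 17 and the diastereomeric cis bromohydrin F5. These are diastereomers because C6 is fixed, and are separated by chromatography at the cost of roughly half the material. The route is rejoined at 17.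

**Step 4.** Ionisation or elimination of the dienyl ester to a triene, or a sluggish [3,3] shift across the bond between two fully substituted carbons, may outrun the rearrangement. Fallback, setting out from 5: Johnson–Claisen rearrangement with MeC(OEt)3 and a trace of propionic acid at 135 °C forms only one quaternary centre, with the same suprafacial chirality transfer, and gives the ethyl ester F6. Two successive enolate methylations (LiN(i-Pr)2, MeI) lead through the monomethyl ester F7 to the gem-dimethyl ester F8, and LiAlH4 reduction rejoins the route at 10.

**Step 7.** Hydrogen abstraction at the isopropenyl methyl group or at the acetal C–H may compete with abstraction at C3, and peroxide by-products may form. Fallback, setting out from 10: the allylic methylene and the primary alcohol are oxidised together with the stoichiometric CrO3–3,5-dimethylpyrazole complex in CH2Cl2 at −20 °C to the keto aldehyde F9. Wittig methoxymethylenation at −78 °C with one equivalent of ylide takes only the aldehyde, which is far more reactive than the conjugated ketone, and gives the enol ether F10. Mild aqueous acid rejoins the route at 15.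

**Step 14.** The peracid may deliver oxygen in part syn to C7, or attack the C7 methylene, giving poor facial or site selectivity.

## Further compounds

F1 | step 10 | (6R,9R,10R)-10-bromo-9-hydroxy-11,11-dimethyl-7-methylidenespiro[5.5]undec-1-en-3-one | C=C1C[C@@H](O)[C@H](Br)C(C)(C)[C@@]12CCC(=O)C=C2
F2 | step 10 | (6R,10R)-10-bromo-11,11-dimethyl-7-methylidenespiro[5.5]undec-1-ene-3,9-dione | C=C1CC(=O)[C@H](Br)C(C)(C)[C@@]12CCC(=O)C=C2
F3 | step 16 | (2S,3S,6R,9S,10R)-9-acetoxy-10-bromo-2-chloro-3,11,11-trimethyl-7-methylidenespiro[5.5]undecan-3-yl trifluoroacetate | C=C1C[C@H](OC(C)=O)[C@H](Br)C(C)(C)[C@@]12CC[C@](C)(OC(=O)C(F)(F)F)[C@@H](Cl)C2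
F4 | step 9 | (2S)-2-bromo-3-methyl-3-[(1R)-4-oxo-1-(prop-1-en-2-yl)cyclohex-2-en-1-yl]butanal | O=C[C@@H](Br)C(C)(C)[C@]1(C(C)=C)CCC(=O)C=C1
F5 | step 9 | (6R,9R,10S)-10-bromo-9-hydroxy-11,11-dimethyl-7-methylidenespiro[5.5]undec-1-en-3-one | C=C1C[C@@H](O)[C@@H](Br)C(C)(C)[C@@]12CCC(=O)C=C2
F6 | step 4 | ethyl 2-[(1R)-1-(prop-1-en-2-yl)cyclohex-2-en-1-yl]acetate | CCOC(=O)C[C@]1(C(C)=C)CCCC=C1
F7 | step 4 | ethyl 2-[(1S)-1-(prop-1-en-2-yl)cyclohex-2-en-1-yl]propanoate (both epimers at C2 of the chain) | CCOC(=O)C(C)[C@]1(C(C)=C)CCCC=C1
F8 | step 4 | ethyl 2-methyl-2-[(1R)-1-(prop-1-en-2-yl)cyclohex-2-en-1-yl]propanoate | CCOC(=O)C(C)(C)[C@]1(C(C)=C)CCCC=C1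
F9 | step 7 | 2-methyl-2-[(1R)-4-oxo-1-(prop-1-en-2-yl)cyclohex-2-en-1-yl]propanal | O=CC(C)(C)[C@]1(C(C)=C)CCC(=O)C=C1
F10 | step 7 | (4R)-4-[(3E/Z)-4-methoxy-2-methylbut-3-en-2-yl]-4-(prop-1-en-2-yl)cyclohex-2-en-1-one | COC=CC(C)(C)[C@]1(C(C)=C)CCC(=O)C=C1
A1 | alternative 1 | spiro vinylogous ester with C2 chloride and C3 triethylsilyl ether, configured as in 25 | O=C1C=C(OCC)CC(C)(C)[C@@]12CC[C@](C)(O[Si](CC)(CC)CC)[C@@H](Cl)C2
A2 | alternative 1 | 6-chloro-3-ethoxy-5,5-dimethyl-6-[3-methyl-3-(triethylsilyloxy)pent-4-en-1-yl]cyclohex-2-en-1-one, carbinol carbon configured as C3 of 25 | O=C1C=C(OCC)CC(C)(C)C1(Cl)CC[C@](C)(O[Si](CC)(CC)CC)C=C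
A3 | alternative 2 | spiro ring A bromide tert-butyldimethylsilyl ether with ring B α-chloro ketone | C=C1C[C@H](O[Si](C)(C)C(C)(C)C)[C@H](Br)C(C)(C)[C@@]12CCC(=O)[C@@H](Cl)C2
A4 | alternative 2 | 2-chloro-4-alkylidenecyclohexanone with C10 bromide, C11 tertiary chloride and C9 silyl ether (C8 cis to C5 at the alkene) | CC(C)(Cl)[C@@H](Br)[C@@H](O[Si](C)(C)C(C)(C)C)C/C(C)=C1\CCC(=O)[C@@H](Cl)C1
A5 | alternative 3 | spiro vinylogous ester with ring B enone | O=C1C=C(OCC)CC(C)(C)[C@@]12CCC(=O)C=C2
A6 | alternative 3 | 4-ethoxy-6,6-dimethyl-2-oxocyclohex-3-ene-1-carbaldehyde (C6 formyl derivative of the dimedone ethyl enol ether) | O=CC1C(=O)C=C(OCC)CC1(C)C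
A7 | alternative 3 | methyl vinyl ketone (but-3-en-2-one) | C=CC(C)=O
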